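The dihydropyran ring of the flavan (O1–C2–C3–C4–C4a–C8a) is opened at C2–C3 by reading C2, which carries O1 and the B-ring carbon C1′, as the carbonyl carbon of an aryl benzoate, and C3–C4 as the inner carbons of an ortho-allyl group on the A-ring. One titanium-mediated carbonyl–olefin metathesis turns ester 11 into 2-aryl-4H-chromene 13, creating C2=C3 as the ring closes; an iridium-catalysed asymmetric hydrogenation then sets C2 as R. The precursor is a simple ester of two separately made arenes. The C8 prenyl group is withheld as a bromide, which also steers the Claisen rearrangement that installs the allyl group, and is added afterwards.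

Key step: step 8

Remark: the stereocentre C2 is read from the SMILES as R (CIP order O1 > C1′ > C3 > H); every chiral SMILES below is drawn to that configuration.

Step 1
Reactants: 1 5-methoxyresorcinol
Product: 2 1-methoxy-3,5-bis(methoxymethoxy)benzene
Conditions: MOMCl (2.5 equiv), i-Pr2NEt, CH2Cl2, 0 °C → rt
Reagents that add atoms: chloromethyl methyl ether, COCCl
Why: Williamson-type O-alkylation of both phenols gives the bis-MOM acetal, whose two chelating groups direct the next metalation.

Step 2
Reactants: 2 1-methoxy-3,5-bis(methoxymethoxy)benzene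
Product: 4 2-bromo-5-methoxy-1,3-bis(methoxymethoxy)benzene, via aryllithium 3 (not isolated)
Conditions: n-BuLi (1.1 equiv), THF, 0 °C; then BrCCl2CCl2Br, −78 °C → rt
Reagents that add atoms: 1,2-dibromotetrachloroethane, BrC(Cl)(Cl)C(Cl)(Cl)Br
Why: Directed ortho-metalation should occur at the carbon flanked by the two chelating OMOM groups in preference to the OMOM/OMe-flanked carbons, and the aryllithium is brominated by halogen transfer.

Step 3
Reactants: 4 2-bromo-5-methoxy-1,3-bis(methoxymethoxy)benzene
Product: 5 2-bromo-5-methoxy-3-(methoxymethoxy)phenol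
Conditions: conc. HCl (cat.), MeOH/CH2Cl2, 0 °C, stopped at partial conversion; recovered 4 recycled
Reagents that add atoms: none
Why: Acid-catalysed transacetalisation with methanol removes one of the two equivalent MOM groups, so the cleavage is statistical and is stopped early, with unreacted 4 returned to the step.

Step 4
Reactants: 5 2-bromo-5-methoxy-3-(methoxymethoxy)phenol
Product: 6 1-(allyloxy)-2-bromo-5-methoxy-3-(methoxymethoxy)benzene
Conditions: allyl bromide, K2CO3, acetone, reflux
Reagents that add atoms: allyl bromide, C=CCBr
Why: Williamson ether synthesis on the single free phenol.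

Step 5
Reactants: 6 1-(allyloxy)-2-bromo-5-methoxy-3-(methoxymethoxy)benzene
Product: 7 2-allyl-6-bromo-3-methoxy-5-(methoxymethoxy)phenol
Conditions: N,N-diethylaniline, 190 °C
Reagents that add atoms: none
Why: Aromatic Claisen [3,3] rearrangement; bromine blocks one ortho position, so the allyl group should be delivered only to the carbon between the ether oxygen and the methoxy group, and tautomerisation frees the phenol needed for acylation.

Step 6
Reactants: 8 3-hydroxy-5-methoxybenzoic acid
Product: 10 3-methoxy-5-(methoxymethoxy)benzoic acid, via MOM ester 9 (not isolated)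
Conditions: MOMCl (2.4 equiv), i-Pr2NEt, CH2Cl2, 0 °C → rt; then 2 M NaOH, MeOH/THF, rt; 1 M HCl to pH 4, 0 °C
Reagents that add atoms: chloromethyl methyl ether, COCCl; sodium hydroxide, [Na+].[OH-]
Why: Double O-alkylation followed by saponification of the labile methoxymethyl ester (acyl–oxygen cleavage) in the same flask leaves the aryl MOM ether in place.

Step 7
Reactants: 7 2-allyl-6-bromo-3-methoxy-5-(methoxymethoxy)phenol; 10 3-methoxy-5-(methoxymethoxy)benzoic acid
Product: 11 2-allyl-6-bromo-3-methoxy-5-(methoxymethoxy)phenyl 3-methoxy-5-(methoxymethoxy)benzoate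
Conditions: DIC, DMAP, CH2Cl2, 0 °C → rt
Reagents that add atoms: none
Why: Steglich esterification, in which the acylpyridinium intermediate acylates even a doubly ortho-substituted phenol under neutral conditions that spare the MOM ethers.

Step 8
Reactants: 11 2-allyl-6-bromo-3-methoxy-5-(methoxymethoxy)phenyl 3-methoxy-5-(methoxymethoxy)benzoate
Product: 13 8-bromo-5-methoxy-7-(methoxymethoxy)-2-[3-methoxy-5-(methoxymethoxy)phenyl]-4H-chromene, via acyclic enol ether 12 (not isolated)
Conditions: Tebbe reagent (4 equiv), pyridine (cat.), THF, −40 → 25 °C; then 65 °C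
Reagents that add atoms: none
Why: Cp2Ti=CH2 released from the Tebbe reagent methylenates the ester carbonyl through an oxatitanacyclobutane to give enol ether 12, and on heating the excess titanium methylidene exchanges with the terminal allyl alkene to place a titanium alkylidene on the future C3, which adds across the enol-ether C=C and cycloreverts to form the C2=C3 bond with loss of ethylene. The closest known reaction type is the Tebbe-mediated cyclisation of olefinic esters to cyclic enol ethers (ester methylenation and ring-closing olefin metathesis in one flask), applied here to an aryl benzoate whose methylenation and ring-closing metathesis are each established separately. The six-membered pyran ring is closed by ring-closing metathesis, that is a [2+2] cycloaddition to a bicyclic titanacyclobutane followed by retro-[2+2], driven by ethylene loss and by conjugation of the new enol ether with the B-ring. No stereocentre is formed, since C2 becomes a prochiral sp2 carbon whose configuration is set in step 9. The step needs chemoselectivity for the ester carbonyl and the allyl terminus and no migration of the allyl double bond into conjugation (which would lead on to a benzofuran); this is secured because 11 holds no other carbonyl or alkene (the prenyl group is still a C8 bromide), the aryl bromide and MOM ethers are inert to Ti(IV) alkylidenes, and the ortho relationship of ester oxygen and allyl group holds the two reacting ends within reach.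

Step 9
Reactants: 13 8-bromo-5-methoxy-7-(methoxymethoxy)-2-[3-methoxy-5-(methoxymethoxy)phenyl]-4H-chromene
Product: 14 (2R)-8-bromo-5-methoxy-7-(methoxymethoxy)-2-[3-methoxy-5-(methoxymethoxy)phenyl]chromane
Conditions: [Ir(cod)(L*)]BArF (1–2 mol%, L* = threonine-derived phosphinite–oxazoline, antipode chosen for Si-face delivery at C2), H2 (50 bar), CH2Cl2, rt
Reagents that add atoms: none
Why: Iridium-catalysed asymmetric hydrogenation of a trisubstituted aryl enol ether with a chiral P,N-ligand complex, a reaction type established for 2-aryl-4H-chromenes; the ligand antipode that delivers hydrogen to the Si face of C2 should set (2R), and the aryl bromide and MOM ethers should be untouched by the homogeneous catalyst.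

Step 10
Reactants: 14 (2R)-8-bromo-5-methoxy-7-(methoxymethoxy)-2-[3-methoxy-5-(methoxymethoxy)phenyl]chromane
Product: 16 (2R)-5-methoxy-7-(methoxymethoxy)-2-[3-methoxy-5-(methoxymethoxy)phenyl]-8-(3-methylbut-2-en-1-yl)chromane, via C8 aryllithium 15 (not isolated)
Conditions: n-BuLi (1.05 equiv), THF, −78 °C; CuBr·SMe2 (20 mol%), prenyl bromide, −78 → 0 °C
Reagents that add atoms: prenyl bromide, CC(C)=CCBr
Why: Bromine–lithium exchange gives the C8 aryllithium, stabilised by the flanking OMOM and ring oxygen, and copper-catalysed allylic substitution on prenyl bromide at its unsubstituted terminus (SN2) should give the linear prenyl group without touching the non-acidic C2 stereocentre.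

Step 11
Reactants: 16 (2R)-5-methoxy-7-(methoxymethoxy)-2-[3-methoxy-5-(methoxymethoxy)phenyl]-8-(3-methylbut-2-en-1-yl)chromane
Product: 17 (2R)-2-(3-hydroxy-5-methoxyphenyl)-5-methoxy-8-(3-methylbut-2-en-1-yl)chroman-7-ol
Conditions: conc. HCl (cat.), MeOH, 0 °C → rt
Reagents that add atoms: none
Why: Acid-catalysed transacetalisation of both aryl MOM ethers with methanol under mild, cold conditions should leave the prenyl alkene, the chroman ether and C2 intact, since the B-ring carries no para oxygen that could stabilise a C2 cation.

Compound list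
1 | 5-methoxyresorcinol (5-methoxybenzene-1,3-diol) | COc1cc(O)cc(O)c1 | starting material
2 | 1-methoxy-3,5-bis(methoxymethoxy)benzene | COCOc1cc(OC)cc(OCOC)c1 | intermediate
3 | 2-lithio-5-methoxy-1,3-bis(methoxymethoxy)benzene (not isolated) | COCOc1cc(OC)cc(OCOC)c1[Li] | intermediate
4 | 2-bromo-5-methoxy-1,3-bis(methoxymethoxy)benzene | COCOc1cc(OC)cc(OCOC)c1Br | intermediate
5 | 2-bromo-5-methoxy-3-(methoxymethoxy)phenol | COCOc1cc(OC)cc(O)c1Br | intermediate
6 | 1-(allyloxy)-2-bromo-5-methoxy-3-(methoxymethoxy)benzene | C=CCOc1cc(OC)cc(OCOC)c1Br | intermediate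
7 | 2-allyl-6-bromo-3-methoxy-5-(methoxymethoxy)phenol | C=CCc1c(O)c(Br)c(OCOC)cc1OC | intermediate
8 | 3-hydroxy-5-methoxybenzoic acid | COc1cc(O)cc(C(=O)O)c1 | starting material
9 | methoxymethyl 3-methoxy-5-(methoxymethoxy)benzoate (not isolated) | COCOC(=O)c1cc(OC)cc(OCOC)c1 | intermediate
10 | 3-methoxy-5-(methoxymethoxy)benzoic acid | COCOc1cc(OC)cc(C(=O)O)c1 | intermediate
11 | 2-allyl-6-bromo-3-methoxy-5-(methoxymethoxy)phenyl 3-methoxy-5-(methoxymethoxy)benzoate | C=CCc1c(OC(=O)c2cc(OC)cc(OCOC)c2)c(Br)c(OCOC)cc1OC | intermediate
12 | 1-[2-allyl-6-bromo-3-methoxy-5-(methoxymethoxy)phenoxy]-1-[3-methoxy-5-(methoxymethoxy)phenyl]ethene (not isolated) | C=CCc1c(OC(=C)c2cc(OC)cc(OCOC)c2)c(Br)c(OCOC)cc1OC | intermediate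
13 | 8-bromo-5-methoxy-7-(methoxymethoxy)-2-[3-methoxy-5-(methoxymethoxy)phenyl]-4H-chromene | COCOc1cc(OC)cc(C2=CCc3c(OC)cc(OCOC)c(Br)c3O2)c1 | intermediate
14 | (2R)-8-bromo-5-methoxy-7-(methoxymethoxy)-2-[3-methoxy-5-(methoxymethoxy)phenyl]chromane | COCOc1cc(OC)cc([C@H]2CCc3c(OC)cc(OCOC)c(Br)c3O2)c1 | intermediate
15 | (2R)-8-lithio-5-methoxy-7-(methoxymethoxy)-2-[3-methoxy-5-(methoxymethoxy)phenyl]chromane (not isolated) | COCOc1cc(OC)cc([C@H]2CCc3c(OC)cc(OCOC)c([Li])c3O2)c1 | intermediate
16 | (2R)-5-methoxy-7-(methoxymethoxy)-2-[3-methoxy-5-(methoxymethoxy)phenyl]-8-(3-methylbut-2-en-1-yl)chromane | COCOc1cc(OC)cc([C@H]2CCc3c(OC)cc(OCOC)c(CC=C(C)C)c3O2)c1 | intermediate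
17 | (2R)-2-(3-hydroxy-5-methoxyphenyl)-5-methoxy-8-(3-methylbut-2-en-1-yl)chroman-7-ol | COc1cc(O)cc([C@H]2CCc3c(OC)cc(O)c(CC=C(C)C)c3O2)c1 | target

Total step count: 11
Longest linear sequence: 10 steps (steps 1–5 and 7–11; step 6 makes the second fragment)

Steps most likely to fail

Step 8. The sequence may stall at the acyclic enol ether, the allyl double bond may migrate into conjugation and lead on to a ring-contracted benzofuran, or the Lewis-acidic aluminium by-product may erode MOM ethers during heating. The fallback sets out from 11: methylenation with the aluminium-free Petasis reagent (Cp2TiMe2, toluene, 70 °C) and isolation of the acyclic enol ether 12 over basic alumina, then ring-closing olefin metathesis of 12 with the Grubbs second-generation ruthenium catalyst (toluene, 60 °C, 1,4-benzoquinone as hydride scavenger), which should give 13, where the route resumes. This replaces a stoichiometric titanium carbonyl–olefin metathesis by a catalytic ruthenium olefin metathesis on an isolated diene and makes no compound outside the list (F0).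

Step 9. Facial discrimination of the enol ether may be poor, or the cationic iridium hydride may open the acid-sensitive enol ether. The fallback sets out from 13: mild hydrolysis (PPTS, wet acetone, rt) should give the phenolic ketone 3-[3-bromo-2-hydroxy-6-methoxy-4-(methoxymethoxy)phenyl]-1-[3-methoxy-5-(methoxymethoxy)phenyl]propan-1-one F1. Corey–Bakshi–Shibata reduction ((R)-Me-CBS, BH3·SMe2 in excess for the phenol, THF), with the aryl group as the large substituent, should give (1S)-3-[3-bromo-2-hydroxy-6-methoxy-4-(methoxymethoxy)phenyl]-1-[3-methoxy-5-(methoxymethoxy)phenyl]propan-1-ol F2. Mitsunobu cyclisation (PPh3, DIAD, THF, 0 °C) then closes the ether with inversion and comes back to the route at 14 as the (2R) isomer.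

Step 11. The liberated C7 hydroxyl may add across the neighbouring prenyl alkene under acid (a dimethylchroman ring), or the alkene may be hydrated. The fallback sets out from 14 and moves the acid step ahead of the prenylation. Methanolic HCl on 14 should give (2R)-8-bromo-2-(3-hydroxy-5-methoxyphenyl)-5-methoxychroman-7-ol F3. Silylation (TBSCl, imidazole, DMF) gives (2R)-8-bromo-7-(tert-butyldimethylsilyloxy)-2-[3-(tert-butyldimethylsilyloxy)-5-methoxyphenyl]-5-methoxychromane F4. A linear-selective Negishi coupling with prenylzinc bromide (Pd(OAc)2, CPhos, THF, rt), which avoids an ortho-lithiated silyl ether, should give (2R)-7-(tert-butyldimethylsilyloxy)-2-[3-(tert-butyldimethylsilyloxy)-5-methoxyphenyl]-5-methoxy-8-(3-methylbut-2-en-1-yl)chromane F5. TBAF (THF, 0 °C) then returns to the route at the target 17 under non-acidic conditions.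

Further compounds
F0 | step 8 | none | none
F1 | step 9 | 3-[3-bromo-2-hydroxy-6-methoxy-4-(methoxymethoxy)phenyl]-1-[3-methoxy-5-(methoxymethoxy)phenyl]propan-1-one | COCOc1cc(OC)cc(C(=O)CCc2c(OC)cc(OCOC)c(Br)c2O)c1
F2 | step 9 | (1S)-3-[3-bromo-2-hydroxy-6-methoxy-4-(methoxymethoxy)phenyl]-1-[3-methoxy-5-(methoxymethoxy)phenyl]propan-1-ol | COCOc1cc(OC)cc([C@@H](O)CCc2c(OC)cc(OCOC)c(Br)c2O)c1
F3 | step 11 | (2R)-8-bromo-2-(3-hydroxy-5-methoxyphenyl)-5-methoxychroman-7-ol | COc1cc(O)cc([C@H]2CCc3c(OC)cc(O)c(Br)c3O2)c1
F4 | step 11 | (2R)-8-bromo-7-(tert-butyldimethylsilyloxy)-2-[3-(tert-butyldimethylsilyloxy)-5-methoxyphenyl]-5-methoxychromane | COc1cc(O[Si](C)(C)C(C)(C)C)cc([C@H]2CCc3c(OC)cc(O[Si](C)(C)C(C)(C)C)c(Br)c3O2)c1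
F5 | step 11 | (2R)-7-(tert-butyldimethylsilyloxy)-2-[3-(tert-butyldimethylsilyloxy)-5-methoxyphenyl]-5-methoxy-8-(3-methylbut-2-en-1-yl)chromane | COc1cc(O[Si](C)(C)C(C)(C)C)cc([C@H]2CCc3c(OC)cc(O[Si](C)(C)C(C)(C)C)c(CC=C(C)C)c3O2)c1
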